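Over 2.0 h at constant temperature, in a closed, stirred flask, I follow free monomer into chains and crystals.

    free monomer + initiator → living end + monomer in chains (k1 = 0.431 M⁻¹ s⁻¹)
    free monomer + living end → monomer in chains + living end, rate k2*[living end]*[free monomer] (k2 = 3.93 M⁻¹ s⁻¹)
    crystals ⇌ monomer in chains, rate k3*(cs3 - [monomer in chains]) while solid is left; crystals form when [monomer in chains] > cs3 (cs3 = 10 mM, k3 = 0.0266 s⁻¹)
    initiator + impurity → spent initiator (k4 = 2010 M⁻¹ s⁻¹)

free monomer 0.020 M; initiator 0.13 mM; impurity 69 µM; time 2.0 h

- maple: doubling the dissolution coefficient of step 3, all else as stated
- birch: doubling the amount of initiator, all else as stated
- oak: doubling the solubility in step 3, all else as stated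

- the monomer in chains and crystals together standing at 2.0 h, as a percentage of the free monomer charged
- the change that raises the amount of monomer in chains and crystals together at 2.0 h, in percent of the free monomer charged most ("none" if none brings more than 2 percentage points) (maple / birch / oak / none)
- amount of monomer in chains and crystals together at 2.0 h, in percent of the free monomer charged, after maple

- amounts and yields of monomer in chains count crystals too
- given per volume of solution although it is solid: crystals
- run time (flask): 2.0 h

**Quickest rung.** In this flask an initiator meets impurity every 7.21 s but free monomer every 116 s, so impurity takes its own charge of initiator first. I therefore put c(living end) at 0.0610 mM, the initiator charge minus the impurity charge.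

**Middle rungs.** The crystal step has a time of 37.6 s, and the surviving initiator a lifetime of 116 s against free monomer.

**Slow rung.** The growth step hands back each living end it uses, so c(living end) stays at 0.0610 mM and the step is pseudo-first-order in free monomer. The survivor half-life, ln 2 over the growth constant times c(living end), is 0.803 h, and since it is much longer than the earlier rungs, c(free monomer) simply halves along it. The solubility is half of the free monomer charged, so I expect crystals from about one half-life on.

**My reckoning.** After 2.0 h this gives 82.2% in chains and crystals. The crystal step trades between two forms counted together and touches neither free monomer nor living ends, so I put maple at 82.2%. Birch lifts c(living end) to 0.191 mM, and my choice is birch.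

**Forecast, result.** The forecast gives 81.7%, chooses birch and puts maple at 81.7%, holding that “Crystallisation only moves material between chains and crystals without touching the living ends or free monomer”. The flask gives 81.8%, and birch gains 18 percentage points, while maple stands at 81.8%.

**Still moving.** At 2.00 h this flask is not at rest: free monomer stands at 18.2%, with c(living end) at 6.10 × 10⁻⁵ M. The neighbour flask, this same charge read at 8.0 h, has had 9.96 survivor half-lives, so I reckon 0.100% free monomer, and it holds 0.10%. Ten times the asked time is 24.9 half-lives for this flask: chains and crystals together reach 100%, free monomer reads 0%, and crystals rise from 31.6% to 50.0%.

The rate constants were drawn at random within sensible limits; the result is computed.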